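Readings and results were generated by integration with constants of no real substance, and the scatter is random.

By the last reading, at 2.50 d, links in this flask, charged with first and second end groups one to one, read 86 %, against 87 % at 2.08 d. The readings so far, and the question, stand here:

| setting | delta | flask |
|---|---|---|
| first end groups | 0.087 M | 0.087 M |
| second end groups | 1 equiv | 1.00 equiv |
| remark | the very flask that is asked about, followed so far |  |
| time |  | 15 d |

- delta (time / d: links / %, first end groups / %): 0.250: 59, 40; 0.625: 76, 22; 1.25: 85, 18; 2.08: 87, 12; 2.50: 86, 16

(standard deviation of a reading: 2 percentage points)

- why nothing more happens at 15 d, or that something still does (it is still moving / all of the first end groups has reacted / the second end groups has run out first)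
- the links standing at 15 d, as a percentage of the first end groups charged

- the analysis behind the earlier runs scatters by 2 percentage points, standard deviation
- the reaction counts as stopped when no species that holds the first end groups changes by six tenths of a point or more over the second half of the time

Read across, each row of this flask closes: links plus first end groups make 99.0 % in the top row and 102 % in the bottom one, so within the scatter of 2 percentage points the first end groups that reacted stand as links. Read down, links rise from 59 % to 85 % by 1.25 d, then lie at 87 % and 86 %, while first end groups remain at 12 % and 16 %. So the readings of this flask levelled off, within their scatter, with first end groups still present, and I looked to the partner as limiting reagent. Each link takes one second end group, so I wrote its balance. The bottom two rows average 86.5 % links, which gives λ = 14 points: λ, the lost share, is the second end groups charged minus the links standing at the end, both in percent of the first end groups charged. My own figure for 15 d was therefore about 86.5 % links, with second end groups run out.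

The forecast said the second end groups has run out first, with 88 % links, between 85.5 % and 91 %, a little above my figure, and read the stall as a loss of second end groups “second end groups were being lost to a slow side reaction”.

The flask gave the second end groups has run out first, with 88.7 % links at 15 d.

    2 second end groups → self-condensation product (k = 0.290 M⁻¹ h⁻¹)
    first end groups + second end groups → links + by-product (k = 3.60 M⁻¹ h⁻¹)

Self-condensation ran beside link formation while second end groups lasted: by 1.50 d it had 99.4 % of its turnover behind it, and second end groups stood at 3.47 % of their charge. Link formation then took links from 85.3 % to 88.6 % by 7.50 d, as second end groups fell to 0.0154 %, leaving 11.3 % of first end groups at 15 d. So λ in this flask came to 11 points. The neighbour flask with 0.400 equiv of second end groups has a smaller λ, 1.4 points, with 38.6 % links.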